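(Readings and results are calculated on assumed constants, noise included.)

The trap in these flasks is to take the charge of second end groups for the level they stand at, when a slow feed can hold that level far below the charge.

| flask | first end groups | second end groups | protic impurity | temperature | remark | time |
|---|---|---|---|---|---|---|
| blue | 0.071 M | 0.0639 M | 3.55 mM | 25 °C | run made earlier |  |
| grey | 0.071 M | 0.043 M | 3.55 mM | 40 °C | run made earlier |  |
| red | 0.071 M | 0.096 M | 3.55 mM | 25 °C | run made earlier |  |
| violet | 0.11 M | 0.0639 M | 3.55 mM | 40 °C | run made earlier |  |
| Friday's | 0.071 M | 0.0639 M (fed, over 6.0 min) | 3.55 mM |  | the addition at 0 °C, then warmed to 40 °C; the feed brings no volume worth counting | 8.0 min |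
| Saturday's | 0.071 M | 0.0639 M | 3.55 mM | 40 °C | everything together at the start | 8.0 min |
| Tuesday's | 0.071 M | 0.0639 M (fed, over 6.0 min) | 3.55 mM | 40 °C | all else is in the flask from the start; the feed brings no volume worth counting | 8.0 min |
| Thursday's | 0.071 M (in portions, 4, over 6.0 min) | 0.0639 M | 3.55 mM | 40 °C | first portion at the start, last at 6.0 min | 8.0 min |

| run | time / min | links / % | rings / % |
|---|---|---|---|
| blue | 3.00 | 26 | 21 |
| blue | 5.00 | 24 | 25 |
| blue | 8.00 | 26 | 23 |
| blue | 10.0 | 27 | 22 |
| blue | 12.0 | 26 | 23 |
| blue | 15.0 | 27 | 25 |
| grey | 1.00 | 11 | 33 |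
| grey | 2.00 | 16 | 35 |
| grey | 3.00 | 14 | 32 |
| grey | 4.00 | 10 | 30 |
| grey | 5.00 | 14 | 32 |
| grey | 6.00 | 11 | 33 |
| red | 2.00 | 34 | 22 |
| red | 4.00 | 34 | 25 |
| red | 6.00 | 34 | 23 |
| red | 8.00 | 36 | 26 |
| red | 10.0 | 33 | 23 |
| red | 12.0 | 34 | 27 |
| violet | 0.500 | 14 | 27 |
| violet | 1.00 | 17 | 23 |
| violet | 2.00 | 14 | 26 |
| violet | 3.00 | 15 | 28 |
| violet | 6.00 | 17 | 23 |

(scatter of a reading: 2 percentage points)

- the numbers in the tables scatter with a standard deviation of 2 percentage points

- which flask leads in share of links in links plus rings ("all alike" within 1.5 percentage points) (Friday's / Saturday's / Tuesday's / Thursday's / all alike)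
- share of links in links plus rings at the end, Friday's
- share of links in links plus rings at the end, Saturday's
- share of links in links plus rings at the end, Tuesday's
- share of links in links plus rings at the end, Thursday's

My reckoning starts from the ratio of links to rings, read against the mean free level, which in a batch run I take as half the charge of second end groups. Grey then gives 0.0552 M and violet 0.0527 M, close although their first end groups differ. So the crossover level, the free second end groups at which links and rings form equally fast, reads, on that half-charge assumption, 0.0539 M at 40 °C, and links over rings is level over crossover, a selectivity factor in concentration units.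

For Saturday's, half the charge gives a share of 37.2 %, and Thursday's, with its second end groups present in full from the start, I put there too. Blue reads, on the same assumption, a lower crossover of 0.0285 M at 25 °C, so I put Friday's, fed at 0 °C and then warmed to 40 °C, in the lead, but I give it no figure of my own, since no earlier run stands at 0 °C.

For Tuesday's, treat consumption as fast and the free level as a steady state. Grey, with the same first end groups and temperature, is on its plateau by 1.00 min, so I take the feed of 0.0106 M min⁻¹ to hold Tuesday's level under 0.0106 M, and Tuesday's share under 16.4 %.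

The forecast named Friday's, with 58 % for Friday's, 32 % for Saturday's, 18 % for Tuesday's and 38 % for Thursday's, and its words were: “Tuesday's starved feed favours rings”.

The flasks give 49.8 % for Friday's, 35.8 % for Saturday's, 0.0234 % for Tuesday's and 31.2 % for Thursday's, so Friday's leads.

    first end groups + second end groups → links (k = 0.720 L mol⁻¹ s⁻¹, Ea = 52.0 kJ mol⁻¹)
    first end groups + second end groups → rings, rate k2*[first end groups] as long as [second end groups] is above zero (k = 0.0280 s⁻¹, Ea = 94.0 kJ mol⁻¹)
    second end groups + protic impurity → quenched reagent (k = 1.50 L mol⁻¹ s⁻¹, Ea = 44.0 kJ mol⁻¹)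
    2 second end groups → homo dimer (k = 1.00 L mol⁻¹ s⁻¹, Ea = 49.0 kJ mol⁻¹)
    (constants at 40 °C)

At the end of its feed, at 6.00 min, Tuesday's holds 0.0614 % of its second end groups, which is 3.92 × 10⁻⁵ M, far less than the crossover reading. A neighbour like Tuesday's, charged with 0.26 M of second end groups, has a feed of 0.0433 M min⁻¹, so the same reckoning puts its share under 44.5 %. That neighbour gives 4.42 %, ending with 0 % of its first end groups and 1.3 % of its second end groups.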